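Readings and results were computed for substances that don't exist; noise was put on by code.

Target in the flask cannot pass the whole substrate charge, and since partner is charged at 1.20 times the substrate, the substrate is the limiting reagent and the curve of target must bend; what matters is whether the bend comes before the asked time.

in all of them: initiator 120 mM

|  | substrate | partner | remark | time |
|---|---|---|---|---|
| larch | 1.5 M | 1.8 M | the very flask that is asked about, followed so far |  |
| birch | 3 M | 1.8 M | run made earlier |  |
| flask | 1.5 M | 1.80 M |  | 2.5 h |

| run | time / min | target / % | substrate / % |
|---|---|---|---|
| larch | 4.00 | 4.7 | 94.2 |
| larch | 12.0 | 14.4 | 86.0 |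
| larch | 20.0 | 22.1 | 77.7 |
| larch | 30.0 | 30.8 | 67.7 |
| larch | 50.0 | 47.1 | 51.5 |
| birch | 10.0 | 5.5 | 95.1 |
| birch | 25.0 | 13.8 | 86.6 |
| birch | 50.0 | 23.7 | 75.3 |
| birch | 80.0 | 32.7 | 67.0 |
| birch | 120 | 42.2 | 57.3 |

(readings scatter by 0.5 percentage points)

- a species is counted by the substrate in it: one ended chains counts as two

- the target in the flask at 2.5 h, as a percentage of the substrate charged
- the substrate in the flask at 2.5 h, as a percentage of the substrate charged
- the ended chains in the flask at 2.5 h, as a percentage of the substrate charged

Counting one partner gone per target, larch, which has the flask's recipe, keeps 60.7% of its partner at 50.0 min, and birch, with twice the substrate, keeps 29.7% at 120 min. On a logarithmic scale these give nearly the same decade time of the partner, the time in which the fraction of partner left falls tenfold: 231 min in larch and 227 min in birch, so 229 min on average as read from these two runs, a pseudo-first-order decay whose decade time differs little between their two substrate charges.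

My reckoning draws the curve from this. Target starts at 0.0121 /min of the charge and reaches 0.5 of it at 53.7 min. The straight decay would reach the full charge at 178 min, later than 150 min, so it may be carried that far: partner left is 22.2% and target 93.4%, after which the curve flattens just under the charge.

The forecast, finding the rate “first order in partner, with no visible initiator fade”, gave target 86%, substrate 9% and ended chains 4%, so its target stands 7.4 percentage points below my reckoning.

The flask gave target 92.8%, substrate 5.11% and ended chains 2.09%.

    initiator → 2 initiating radical (k = 0.0560 /h)
    substrate + initiating radical → capped initiator + first chain carrier (k = 18000 /M/s)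
    partner + first chain carrier → target + second chain carrier (k = 4.50 × 10⁶ /M/h)
    substrate + second chain carrier → by-product + first chain carrier (k = 3.10 × 10⁶ /M/h)
    2 first chain carrier → ended chains (k = 1.00 × 10⁸ /M/s)

In the flask, partner with first chain carrier made target while substrate with second chain carrier made by-product, the first of these steps having 69% of its turnover up to 2.50 h behind it at 1.25 h, and partner came down to 23% of its charge at 2.50 h against the 22.2% from the decade time. In the neighbour flask with partner at 0.45 M, the same decade time gives target 23.4% of the substrate charged at 2.5 h, and at that time that flask holds 23.2% with 23% of its partner left.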